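**Retrosynthetic overview**

1. Target 19 comes from the protected flavone 18 by one Lewis-acid operation that cleaves the carbonyl-chelated 5-O-methyl group and both benzyl ethers.
2. 18 is cut at C3–C4 and O1–C2 of the pyranone ring C into salicylaldehyde 9 (formyl carbon = C4, phenol oxygen = O1) and aroyl sulfoxonium ylide 16 (ylide carbon = C3, aroyl carbon = C2). The feature used is that C4 (on C4a) and O1 (on C8a) are ortho on a ring A that bears oxygen at C5–C8, so ring A has no aryl C–H.
3. 9 comes from 2,3,4,5-tetramethoxyphenol 7 by ortho-formylation; 7 comes from 2,3,4-trimethoxybenzaldehyde 1 by Dakin oxidation, O-methylation and ortho-lithiation/borylation/oxidation.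
4. 16 comes from 2,5-dihydroxybenzoic acid 10 (benzylation, saponification, acid chloride) and trimethylsulfoxonium iodide 13, which supplies C3.
5. Ring order: rings A and B are bought as benzenes; ring C is the only ring made, in step 7.

Key step: step 7

Assumption: the target has no stereocentre and the C2–C1′ bond rotates freely, so it is one achiral compound and no stereocontrol is needed.

**Route**

Step 1
Reactants: 1 2,3,4-trimethoxybenzaldehyde
Product: 3 2,3,4-trimethoxyphenol, via 2,3,4-trimethoxyphenyl formate 2 (not isolated)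
Conditions: 30% aq. H2O2 (1.3 equiv), H2SO4 (cat.), MeOH, rt
Reagents that add atoms: hydrogen peroxide, OO
Why: Acid-catalysed Dakin oxidation, in which the ortho- and para-methoxy groups make the aryl group migrate to the peroxide oxygen and the aryl formate is methanolysed in the same pot.

Step 2
Reactants: 3 2,3,4-trimethoxyphenol
Product: 4 1,2,3,4-tetramethoxybenzene
Conditions: MeI (1.5 equiv), K2CO3 (2 equiv), acetone, reflux
Reagents that add atoms: iodomethane, CI
Why: Williamson O-methylation of the only acidic hydroxyl group.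

Step 3
Reactants: 4 1,2,3,4-tetramethoxybenzene
Product: 7 2,3,4,5-tetramethoxyphenol, via 2,3,4,5-tetramethoxyphenyllithium 5 (not isolated), via lithium trimethoxy(2,3,4,5-tetramethoxyphenyl)borate 6 (not isolated)
Conditions: n-BuLi (1.2 equiv), TMEDA (1.2 equiv), THF, 0 °C to rt; B(OMe)3 (1.5 equiv), −78 °C to rt; AcOH, 30% H2O2, 0 °C; reductive work-up, N2
Reagents that add atoms: hydrogen peroxide, OO
Why: Methoxy-directed ortho-lithiation (the two ring hydrogens are equivalent), borylation and oxidative 1,2-shift of the aryl group from boron to oxygen, the standard lithiation–borylation–oxidation route to phenols.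

Step 4
Reactants: 7 2,3,4,5-tetramethoxyphenol
Product: 9 2-hydroxy-3,4,5,6-tetramethoxybenzaldehyde, via 2-(hydroxymethyl)-3,4,5,6-tetramethoxyphenol 8 (not isolated)
Conditions: MgCl2 (anhydrous, 2 equiv), Et3N (4 equiv), (CH2O)n (6 equiv), MeCN, reflux, N2; 1 M HCl work-up
Reagents that add atoms: paraformaldehyde (as formaldehyde), C=O
Why: Magnesium-phenoxide-directed ortho-formylation (Casnati–Skattebøl) at the only free ring position, where the hydroxymethyl intermediate is oxidised by hydride transfer to a second formaldehyde.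

Step 5
Reactants: 10 2,5-dihydroxybenzoic acid
Product: 12 2,5-bis(benzyloxy)benzoic acid, via benzyl 2,5-bis(benzyloxy)benzoate 11 (not isolated)
Conditions: BnBr (3.5 equiv), K2CO3 (4.5 equiv), DMF, 60 °C; then 2 M NaOH, MeOH, 70 °C; ether wash, HCl to pH 2
Reagents that add atoms: benzyl bromide, BrCc1ccccc1
Why: Williamson benzylation of both phenols and the carboxylate, then saponification of the benzyl ester in the same pot, to which aryl benzyl ethers are inert.

Step 6
Reactants: 12 2,5-bis(benzyloxy)benzoic acid; 13 trimethylsulfoxonium iodide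
Product: 16 1-[2,5-bis(benzyloxy)phenyl]-2-[dimethyl(oxo)-λ6-sulfanylidene]ethan-1-one, via 2,5-bis(benzyloxy)benzoyl chloride 14 (not isolated), via dimethylsulfoxonium methylide 15 (not isolated)
Conditions: (COCl)2 (1.3 equiv), DMF (cat.), CH2Cl2, 0 °C to rt, evaporate; 13 (3.2 equiv), KOt-Bu (3.1 equiv), THF, reflux 2 h, then crude 14 in THF, 0 °C to rt
Reagents that add atoms: none
Why: C-acylation of the Corey–Chaykovsky ylide by the acid chloride, after which a second equivalent of methylide deprotonates the acylsulfoxonium salt to the stabilised β-keto sulfoxonium ylide.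

Step 7
Reactants: 9 2-hydroxy-3,4,5,6-tetramethoxybenzaldehyde; 16 1-[2,5-bis(benzyloxy)phenyl]-2-[dimethyl(oxo)-λ6-sulfanylidene]ethan-1-one
Product: 18 2-[2,5-bis(benzyloxy)phenyl]-5,6,7,8-tetramethoxy-4H-chromen-4-one, via 1-[2,5-bis(benzyloxy)phenyl]-3-(2-hydroxy-3,4,5,6-tetramethoxyphenyl)propane-1,3-dione 17 (not isolated)
Conditions: 16 (1.5 equiv), [Cp*RhCl2]2 (4 mol %), AgSbF6 (16 mol %), CsOAc (0.5 equiv), AcOH (1 equiv), DCE, 80 °C, N2
Reagents that add atoms: none
Why: Acetate-assisted, phenoxide-directed cleavage of the formyl C–H of 9 at Cp*Rh(III) should give a five-membered acyl rhodacycle; ylide 16 binds through carbon and loses DMSO to form a rhodium carbene, the acyl group migrates onto the carbene carbon (C3–C4 bond), and protonolysis by AcOH releases the o-hydroxyaryl 1,3-diketone 17 and the catalyst. The closest known reaction type is the Cp*Rh(III)-catalysed annulation of salicylaldehydes with aroyl sulfoxonium ylides to flavones, applied here to a more substituted pair. Ring C then closes by 6-exo-trig addition of the phenol oxygen to the aryl ketone carbonyl of 17 (O1–C2 bond), and acid-promoted loss of water from the hemiketal gives the pyranone. No stereocentre is formed. The step needs chemoselectivity for the formyl C–H and one direction of cyclisation: ring A of 9 has no aryl C–H and its anionic phenoxide should outcompete the weakly directing ylide carbonyl for rhodium, while the benzyl ethers on ring B leave the ring-A phenol as the only nucleophile for the ketone.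

Step 8
Reactants: 18 2-[2,5-bis(benzyloxy)phenyl]-5,6,7,8-tetramethoxy-4H-chromen-4-one
Product: 19 5,2',5'-trihydroxy-6,7,8-trimethoxyflavone
Conditions: BCl3 (1 M in CH2Cl2, 6 equiv), C6HMe5 (6 equiv), CH2Cl2, −78 °C to 0 °C (to rt if the 5-OMe persists); degassed aq. HCl work-up, N2
Reagents that add atoms: none
Why: Lewis-acid ether cleavage in which BCl3 bridges the C4 carbonyl and the peri 5-methoxy oxygen so that chloride removes only that methyl group, while the benzyl ethers ionise and pentamethylbenzene traps the benzyl cation by Friedel–Crafts alkylation; the unchelated 6-, 7- and 8-methoxy groups should remain.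

**Compound list**

1 | 2,3,4-trimethoxybenzaldehyde | COc1ccc(C=O)c(OC)c1OC | starting material
2 | 2,3,4-trimethoxyphenyl formate | COc1ccc(OC=O)c(OC)c1OC | intermediate
3 | 2,3,4-trimethoxyphenol | COc1ccc(O)c(OC)c1OC | intermediate
4 | 1,2,3,4-tetramethoxybenzene | COc1ccc(OC)c(OC)c1OC | intermediate
5 | 2,3,4,5-tetramethoxyphenyllithium | [Li]c1cc(OC)c(OC)c(OC)c1OC | intermediate
6 | lithium trimethoxy(2,3,4,5-tetramethoxyphenyl)borate | [Li+].CO[B-](OC)(OC)c1cc(OC)c(OC)c(OC)c1OC | intermediate
7 | 2,3,4,5-tetramethoxyphenol | COc1cc(O)c(OC)c(OC)c1OC | intermediate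
8 | 2-(hydroxymethyl)-3,4,5,6-tetramethoxyphenol | COc1c(O)c(CO)c(OC)c(OC)c1OC | intermediate
9 | 2-hydroxy-3,4,5,6-tetramethoxybenzaldehyde | COc1c(O)c(C=O)c(OC)c(OC)c1OC | intermediate
10 | 2,5-dihydroxybenzoic acid | O=C(O)c1cc(O)ccc1O | starting material
11 | benzyl 2,5-bis(benzyloxy)benzoate | O=C(OCc1ccccc1)c1cc(OCc2ccccc2)ccc1OCc1ccccc1 | intermediate
12 | 2,5-bis(benzyloxy)benzoic acid | O=C(O)c1cc(OCc2ccccc2)ccc1OCc1ccccc1 | intermediate
13 | trimethylsulfoxonium iodide | C[S+](C)(C)=O.[I-] | starting material
14 | 2,5-bis(benzyloxy)benzoyl chloride | O=C(Cl)c1cc(OCc2ccccc2)ccc1OCc1ccccc1 | intermediate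
15 | dimethylsulfoxonium methylide | C=S(C)(C)=O | intermediate
16 | 1-[2,5-bis(benzyloxy)phenyl]-2-[dimethyl(oxo)-λ6-sulfanylidene]ethan-1-one | CS(C)(=O)=CC(=O)c1cc(OCc2ccccc2)ccc1OCc1ccccc1 | intermediate
17 | 1-[2,5-bis(benzyloxy)phenyl]-3-(2-hydroxy-3,4,5,6-tetramethoxyphenyl)propane-1,3-dione | COc1c(O)c(C(=O)CC(=O)c2cc(OCc3ccccc3)ccc2OCc2ccccc2)c(OC)c(OC)c1OC | intermediate
18 | 2-[2,5-bis(benzyloxy)phenyl]-5,6,7,8-tetramethoxy-4H-chromen-4-one | COc1c(OC)c(OC)c2c(=O)cc(-c3cc(OCc4ccccc4)ccc3OCc3ccccc3)oc2c1OC | intermediate
19 | 5,2',5'-trihydroxy-6,7,8-trimethoxyflavone | COc1c(OC)c(O)c2c(=O)cc(-c3cc(O)ccc3O)oc2c1OC | target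

**Summary**

Total step count: 8 (steps 1–4 on the ring-A line, steps 5–6 on the ylide branch, steps 7–8 after convergence).
Longest linear sequence: 6 steps (1 → 3 → 4 → 7 → 9 → 18 → 19).

**Steps most likely to fail**

Step 7 (key annulation). The formyl group of 9 is flanked by two ortho substituents, and the phenoxide with its neighbouring 3-methoxy group may hold rhodium in an unproductive O,O-chelate. Formyl C–H cleavage could then be slow, and the ylide could be used up by carbene dimerisation or by ketone-directed activation of its own C6′–H. The fallback is a Baker–Venkataraman sequence that sets out from phenol 7 and acid chloride 14 (made from 12 as in step 6). Phenol 7 would be C-acetylated at its only free position with AcOH/BF3·OEt2 at 80 °C to give 1-(2-hydroxy-3,4,5,6-tetramethoxyphenyl)ethan-1-one F1. O-Acylation of F1 with 14 (pyridine, cat. DMAP, CH2Cl2) should give 2-acetyl-3,4,5,6-tetramethoxyphenyl 2,5-bis(benzyloxy)benzoate F2. KOt-Bu in THF should then move the aroyl group from oxygen to the acetyl carbon and give diketone 17, where the route is rejoined; p-TsOH in warm toluene closes 17 to 18.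

Step 8 (global deprotection). A second methyl group (6-OMe) may be lost once the 5-O–boron chelate has formed, or the chelated methyl ether may survive at the low temperature that suits the debenzylation. The electron-rich hydroquinone ring may also be C-benzylated, or be oxidised by air to the quinone during work-up. The fallback sets out from 18 and splits the deprotection into two orthogonal operations. Hydrogenolysis (H2, 1 atm, Pd/C, EtOAc–THF) should give 2-(2,5-dihydroxyphenyl)-5,6,7,8-tetramethoxy-4H-chromen-4-one F3. AlCl3 in MeCN at rt, which cleaves only the peri methyl ether under chelation control, should then give 19.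

Step 4 (ortho-formylation). Magnesium may be held between the phenoxide and the adjacent methoxy oxygen so that hydroxymethylation is sluggish, and the very electron-rich phenoxide may degrade oxidatively at reflux. The fallback sets out from 7 and uses directed metalation. MOMCl/i-Pr2NEt in CH2Cl2 should give 1,2,3,4-tetramethoxy-5-(methoxymethoxy)benzene F4. n-BuLi in THF at 0 °C (lithiation at the single ring hydrogen, directed by the MOM ether) followed by DMF should give 2,3,4,5-tetramethoxy-6-(methoxymethoxy)benzaldehyde F5. HCl in MeOH at 40 °C then removes the acetal and returns to the route at 9.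

**Further compounds**

F1 | step 7 | 1-(2-hydroxy-3,4,5,6-tetramethoxyphenyl)ethan-1-one | CC(=O)c1c(O)c(OC)c(OC)c(OC)c1OC
F2 | step 7 | 2-acetyl-3,4,5,6-tetramethoxyphenyl 2,5-bis(benzyloxy)benzoate | CC(=O)c1c(OC(=O)c2cc(OCc3ccccc3)ccc2OCc2ccccc2)c(OC)c(OC)c(OC)c1OC
F3 | step 8 | 2-(2,5-dihydroxyphenyl)-5,6,7,8-tetramethoxy-4H-chromen-4-one | COc1c(OC)c(OC)c2c(=O)cc(-c3cc(O)ccc3O)oc2c1OC
F4 | step 4 | 1,2,3,4-tetramethoxy-5-(methoxymethoxy)benzene | COCOc1cc(OC)c(OC)c(OC)c1OC
F5 | step 4 | 2,3,4,5-tetramethoxy-6-(methoxymethoxy)benzaldehyde | COCOc1c(C=O)c(OC)c(OC)c(OC)c1OC
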